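# Proposed synthesis of CNP0335239.1 by α,α′-annulation of a cyclobutanone enamine

## Analysis of the target

- The target is a tricyclic diester built on a cyclobutane. Ring atoms are numbered C1 (senecioate carbinol), C2 (CH2), C3 (isovalerate carbinol), C4 (gem-dimethyl carbon), C5, C6, C7 (ketone), C8 (=CH), C9 (methyl-bearing alkene carbon), C10 and C11 (methyl-bearing quaternary carbon). The four-membered ring is C5–C6–C11–C10.
- One face of the cyclobutane is spanned at C6/C10 by the enone unit C7(=O)–C8=C9(CH3), giving a bicyclo[3.1.1]heptenone. The other face is spanned at C5/C11 by the chain C1–C2–C3–C4, giving the seven-membered ring. Both cis-1,3 pairs of the cyclobutane are therefore bridged, on opposite faces.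
- There are six stereocentres. C5, C6, C10 and C11 are locked by the two bridges, with the C11 methyl and the C5 hydrogen on the enone side. C1 and C3 carry their acyloxy groups trans across the seven-membered ring (a 1,3-anti diol diester). By CIP the target is 1R,3R,5S,6R,10R,11R in this numbering.
- Apart from the difference between C7 and C9, the carbon cage has a mirror plane through C5, C11 and C8. The skeleton therefore gives almost no bias at C1 and C3: one of them needs reagent control and the other relative control.
- Sensitive points: C6 is a cyclobutane carbon α to the C7 ketone, so an alkoxide or hydroxyl at C5 would open the four-membered ring by retro-aldol cleavage while C7 is a carbonyl. The senecioate can deconjugate under base. The two esters sit on very similar neopentyl carbinols and must be told apart.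
- The synthesis is hard because of strain, two quaternary carbons (C4, C11) and the fact that C5 and C11 are each shielded on both faces.
- The strategy rests on one feature: C6 and C10 both flank C5. A cyclobutanone with C5 as carbonyl and C11 as its 3-position offers both α-carbons for bridging by the three-carbon unit C7–C8–C9 in one operation.

## Retrosynthetic reasoning

**C1–O acyl bond.** The senecioate of 25 is cut last, giving alcohol 23 and acid chloride 24. The unsaturated ester is the most base-sensitive group and is best introduced after all carbanion and hydride chemistry. The forward step is an acylation of a neopentyl carbinol without deconjugation.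

**C1–H bond and C3–O acyl bond together.** Hydroxy ester 23 is traced to ketol 21 and aldehyde 22 by an Evans–Tishchenko transform. This one cut sets C1 relative to C3 (anti, by intramolecular hydride delivery) and places the isovalerate on C3, so the two near-identical carbinols never have to be differentiated by selective acylation. The forward step must reduce the C1 ketone but leave the C7 enone, which has no β-hydroxyl and cannot take part.

**C1–C2 bond (seven-membered ring) and unmasking of the enone.** Ketol 21 comes from tricyclic keto sulfone 19, in which C2 carries a phenylsulfonyl group and the enone is held as a silyl dienol ether. Keto sulfone 19 is opened at C1–C2 to hydroxy sulfone 18. The cut is placed here because the two ends, the C11 ester carbon and C2, sit on substituents that are cis-1,3 on the cyclobutane and so are held close. The sulfone makes C2 a nucleophile and is removed afterwards. The forward reaction is an intramolecular acylation of the sulfonyl carbanion by the tert-butyl ester, followed by reductive desulfonylation and hydrolysis of the enol ether.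

**C3 stereocentre and C2–C3 bond.** Hydroxy sulfone 18 comes from keto sulfone 17 by a catalyst-controlled ketone reduction. This is the one point where an external chiral reagent is used, because C3 is flanked by a quaternary carbon and a CH2 group, the ideal case for reagent control. Keto sulfone 17 is cut at C2–C3 to methyl ester 15 and sulfone 16. The forward acylation must take the methyl ester and leave the tert-butyl ester on C11.

**C4 methyl groups, C5–H bond and C4–C5 bond.** Ester 15 is simplified by removing the two C4 methyl groups (monoester 13), then the C5 hydrogen (alkylidene ester 12), then the C4=C5 double bond (ketone 10 and silyl acetate 11). This order is chosen because reagents reach C5 more easily from the side of the three-carbon bridge than from the side of the C11 ester. A carbon nucleophile added to the C5 ketone would therefore end on the wrong face. Bringing carbon in as an sp2 unit and adding hydrogen last puts the hydrogen on the bridge side and pushes C4 to the ester side, where the ring must later close. No C5 hydroxyl is ever formed, so no deoxygenation is needed.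

**Masking of C7.** Ketone 10 is the silyl dienol ether of diketone 9. Diketone 9 is a non-enolisable β-diketone with a strained cyclobutanone, and any alkoxide at C5 would fragment the C5–C6 bond while C7 is a carbonyl. Converting the enone to its dienol ether in the first step after the annulation removes that pathway for the whole middle of the route, and the bridge becomes flat, which opens the face from which hydrogen is to be delivered to C5.

**C9–C10 and C6–C7 bonds (the key disconnection).** Diketone 9 is cut across both bonds to enamine 4 and acid chloride 7. This takes the six-membered enone ring off in one step and reduces the problem to a symmetrical four-membered ketone. The forward reaction must form both bonds on the same face of the cyclobutane, on the face away from the ester, and must distinguish the two enantiotopic α-carbons.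

**Precursors.** Enamine 4 is the condensation product of ketone 2 with amine 3, and ketone 2 is the tert-butyl ester of acid 1. Acid chloride 7 comes from acid 6, the hydrochlorination product of ynoic acid 5. The Z geometry of 7 is deliberate: a substitution at C9 with retention then places C10 cis to the acyl group, as the ring requires.

## Alternatives that were turned down

**Alternative 1: carbonyl-ene closure of the enone ring.**
- Disconnection: C7–C8, made last, on a cyclobutane that already carries the seven-membered ring with both oxygens.
- Forward key step: Me2AlCl promotes an intramolecular ene reaction between an aldehyde (C7) on C6 and an isopropenyl group on C10, while C6 equilibrates through the enol. The product is homoallylic alcohol A1, with a C7 hydroxyl and an exocyclic methylene on C9.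
- For it: Lewis-acid ene closures to six-membered rings are well known. The epimerisable aldehyde funnels both C6 epimers into the one that can cyclise. The oxygenation at C1 and C3 can be set before the cage is rigid. On precedent for the key bond formation this alternative is stronger than the chosen route.
- Against it: the substrate is a tetrasubstituted cyclobutane, already bridged by the seven-membered ring, with four stereocentres and the quaternary C11 in place. Its assembly is the real problem and is not solved by the key step. A1 still needs oxidation at C7 and migration of the exocyclic alkene into conjugation. The aldehyde α to a strained ring is exposed to Me2AlCl in the presence of an ester and a silyl ether.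
- Comparison: the chosen route offers, in place of a precedented ene step, the formation of two C–C bonds, one ring and three stereocentres in one step from a four-carbon ring available in one step.

**Alternative 2: one-carbon insertion into an acyloin-derived bridge.**
- Disconnection: C1–C2 and C2–C3, with C1 and C3 first joined directly.
- Forward key step: Et2Zn/CH2I2 cyclopropanates a bis(silyloxy)alkene C1=C3, and FeCl3 or mild acid cleaves the C1–C3 bond to give the seven-membered 1,3-diketone A2, which has a C7 methylene.
- For it: the acyloin closure across two cis-1,3 ester groups is well matched to the geometry, and the insertion supplies C2 cleanly. In ring-forming reliability it is at least equal to the sulfone acylation used here.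
- Against it: A2 has two ketones on a cage that is nearly mirror-symmetric. C1 and C3 would have to be reduced with absolute control on an enolised β-diketone, and the two resulting carbinols then acylated differently. The C7 ketone must be introduced late by allylic oxidation.
- Comparison: the chosen route sets C3 by catalyst control on an acyclic ketone with a quaternary neighbour, and sets C1 and the ester placement in a single directed hydride transfer. It also carries the C7 oxygen from the key step onward.

**Alternative 3: epoxide-triggered cyclopropanol-to-cyclobutanone expansion.**
- Disconnection: C10–C11, by ring expansion.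
- Forward key step: MgBr2 or BF3·OEt2 opens a C11–C1 epoxide at C11, a cyclopropane bond migrates to C11 and the C6 silyl ether collapses to a ketone. The product is bicyclo[4.1.1]octan-8-one A3, with the C10 ester, C11 methyl, C1 hydroxyl and C3 dioxolane.
- For it: the migration is stereospecific, so the quaternary centre C11 and its relation to C1 are fixed by the substrate and not by an auxiliary. On that point it is stronger than the chosen key step. The seven-membered ring and its oxygens are in place early.
- Against it: the substrate (a cyclopropanol ether fused to a seven-membered ring with a tetrasubstituted epoxide) is long to make. After A3 the whole enone ring must still be built across the cyclobutanone. C6 is then a carbonyl that has to become a C–H carrying the acyl bridge, at a one-carbon bridge that is hindered on both faces.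
- Comparison: the chosen route builds the bicyclo[3.1.1] enone first and directly, and pays for this with less certain stereocontrol in its key step.

Key step: step 5

## Remarks on the chemistry

- Locants C1–C11 are those defined in the analysis and are used for all intermediates.
- Compounds 1, 3, 5, 11, 16, 22 and 24 are taken to be catalogue chemicals.
- Diketone 9 is not stored; it is taken into step 6 on the day it is made.

## Route

Step 1
Reactants: 1 1-methyl-3-oxocyclobutane-1-carboxylic acid
Product: 2 tert-butyl 1-methyl-3-oxocyclobutane-1-carboxylate
Conditions: tert-butyl 2,2,2-trichloroacetimidate (2 equiv), BF3·OEt2 (cat.), CH2Cl2/cyclohexane, rt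
Reagents that add atoms: tert-butyl 2,2,2-trichloroacetimidate, CC(C)(C)OC(=N)C(Cl)(Cl)Cl
Why: Acid-catalysed tert-butylation of a carboxylic acid by the imidate leaves the ketone untouched; the bulky ester is wanted as the facial shield in steps 5 and 8.

Step 2
Reactants: 2 tert-butyl 1-methyl-3-oxocyclobutane-1-carboxylate; 3 (S)-2-(methoxymethyl)pyrrolidine
Product: 4 tert-butyl 3-[(2S)-2-(methoxymethyl)pyrrolidin-1-yl]-1-methylcyclobut-2-ene-1-carboxylate (both positions of the C=C bond, in equilibrium)
Conditions: 3 (1.05 equiv), 4 Å molecular sieves, toluene, rt; filter, concentrate, use crude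
Reagents that add atoms: none
Why: Enamine condensation of a strained, electrophilic cyclobutanone with a secondary amine, driven by removal of water; the two double-bond isomers are epimers at the quaternary carbon and interconvert, so nothing is fixed yet.

Step 3
Reactants: 5 but-2-ynoic acid
Product: 6 (Z)-3-chlorobut-2-enoic acid
Conditions: LiCl (1.5 equiv), AcOH, MeCN, 80 °C
Reagents that add atoms: lithium chloride, [Li+].[Cl-]
Why: Conjugate addition of chloride to the ynoic acid followed by anti protonation (hydrohalogenation of 2-alkynoic acids) gives the isomer with chlorine cis to the carboxyl group.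

Step 4
Reactants: 6 (Z)-3-chlorobut-2-enoic acid
Product: 7 (Z)-3-chlorobut-2-enoyl chloride
Conditions: (COCl)2 (1.2 equiv), DMF (cat.), CH2Cl2, 0 °C → rt; evaporate, use at once
Reagents that add atoms: oxalyl chloride, O=C(Cl)C(Cl)=O
Why: Standard acid chloride formation through the chloroiminium catalyst; low temperature and immediate use keep the alkene geometry.

Step 5
Reactants: 4 enamine; 7 (Z)-3-chlorobut-2-enoyl chloride
Product: 9 tert-butyl (1R,5R,6R)-4,6-dimethyl-2,7-dioxobicyclo[3.1.1]hept-3-ene-6-carboxylate, via bicyclic iminium chloride 8 (not isolated)
Conditions: 7 (1.05 equiv, slow addition), 2,6-lutidine (2.2 equiv), CH2Cl2, −40 °C → rt; then aq. NaOAc/AcOH (pH 5), 0 °C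
Reagents that add atoms: water, O
Why: Proposed new method: the enamine carbon C10 of 4 adds to C9 of 7 and expels chloride (vinylic substitution by addition–elimination, which leaves the new C–C bond cis to the acyl chloride only if chlorine was cis, hence the Z reagent), 2,6-lutidine moves the enamine to the other α-carbon, and that carbon (C6) is acylated intramolecularly in a 6-exo-trig closure onto the acid chloride to give iminium 8, which buffered water hydrolyses to the C5 ketone; if N-acylation with aza-Claisen shift or C-acylation came first, the same two bonds would form and chloride would leave by E1cB. The closest known reaction is the α,α′-annulation of cyclohexanone and cyclopentanone enamines by acryloyl and crotonoyl chlorides to bicyclo[3.3.1]nonane-2,9-diones and their [3.2.1] homologues; new here are the cyclobutanone enamine, the strained [3.1.1] product and the β-chlorine that delivers the enone directly. The six-membered ring has to span cis-1,3 positions of the cyclobutane, so C6 and C10 are necessarily cis to each other. C11 becomes stereogenic through the choice of face: both bonds form on the face away from the tert-butyl ester, whose position in the product (anti to the enone, over the sp2 carbon C5) is the uncrowded one, so the methyl ends syn to the enone. The absolute configuration depends on which enantiotopic α-carbon is alkenylated (C10) and which is acylated (C6): in the enamine rotamer that has the pyrrolidine stereocentre on the side of the C=C bond, the (S)-methoxymethyl arm covers the ester face of one double-bond isomer (matched with the ring bias) and the open face of the other (mismatched), and the isomers interconvert through the iminium. The step needs C–C bond formation instead of ketene formation from 7 (hence a weak, hindered base), a single annulation (slow addition of 7) and survival of the β-diketone: both α-carbons are bridgeheads, so 9 can neither enolise nor racemise, and the hydrolysis is run at pH 5 so that the protonated carbinolamine loses the amine and not the C5–C6 bond.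

Step 6
Reactants: 9 bicyclic enone-dione ester
Product: 10 tert-butyl 6-methyl-4-methylidene-7-oxo-2-(triisopropylsilyloxy)bicyclo[3.1.1]hept-2-ene-6-carboxylate (C7 enone held as silyl dienol ether; C5 ketone free; configuration as in 9)
Conditions: iPr3SiOTf (1.2 equiv), Et3N (2 equiv), CH2Cl2, −78 → 0 °C
Reagents that add atoms: triisopropylsilyl trifluoromethanesulfonate, CC(C)[Si](C(C)C)(C(C)C)OS(=O)(=O)C(F)(F)F
Why: Soft enolisation of the enone; C6 and C10 are bridgeheads, so only the C9 methyl can be deprotonated and a single extended silyl dienol ether forms. With C7 no longer a carbonyl, an alkoxide at C5 cannot cleave the C5–C6 bond, and the bridge is now flat.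

Step 7
Reactants: 10 silyl dienol ether ketone; 11 methyl 2-(trimethylsilyl)acetate
Product: 12 alkylidene ester, the C5=C4H–CO2CH3 derivative of 10 (E/Z mixture at C5=C4, both usable)
Conditions: 11, LiN(iPr)2, THF, −78 °C; then 10, −78 °C → rt
Reagents that add atoms: none
Why: Peterson olefination: the small, reactive lithium enolate of the α-silyl ester adds to the hindered but strained cyclobutanone and the β-silyl alkoxide eliminates at once; carbon is brought in as an sp2 unit so that the configuration of C5 is decided by the hydrogen added next.

Step 8
Reactants: 12 alkylidene ester
Product: 13 saturated ester, C5–H on the side of the silyloxydiene bridge and the CH2CO2CH3 group (C4) on C5 cis to the tert-butyl ester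
Conditions: Cu(OAc)2·H2O (5 mol %), 1,2-bis(diphenylphosphino)benzene (5 mol %), (MeO)2MeSiH (3 equiv), tBuOH (3 equiv), toluene, rt
Reagents that add atoms: none
Why: Copper hydride 1,4-reduction of a β,β-disubstituted enoate; the silyl dienol ether and the isolated ester do not react. Hydride should reach C5 from the flat bridge side because the other face is covered by the tert-butyl ester, the same sense in which hydride adds to the bridge ketone of chrysanthenone, where the opposite one-carbon bridge carries a methyl group; this sets C5 (H syn to the enone, C4 anti).

Step 9
Reactants: 13 saturated ester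
Product: 15 gem-dimethyl ester (C5–C(CH3)2–CO2CH3), via monomethyl ester 14 (not isolated)
Conditions: LiN(iPr)2, THF, −78 °C, then MeI; second cycle LiN(iPr)2, DMPU, MeI, −78 → 0 °C
Reagents that add atoms: iodomethane, CI
Why: Two successive ester enolate alkylations build the quaternary carbon C4; the tert-butyl ester has no α-hydrogen and the silyl dienol ether is inert to amide base and iodomethane.

Step 10
Reactants: 15 gem-dimethyl ester; 16 methyl phenyl sulfone
Product: 17 β-keto sulfone (C4–C3(=O)–C2H2–SO2Ph)
Conditions: 16 (3 equiv), n-BuLi (3 equiv), THF, −78 → 0 °C; then 15, 0 °C → rt; aq. NH4Cl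
Reagents that add atoms: none
Why: Claisen-type acylation of the sulfonyl carbanion by the methyl ester; the product is deprotonated as formed, which stops over-addition, and the tert-butyl ester on the quaternary ring carbon is too poor an electrophile to compete.

Step 11
Reactants: 17 β-keto sulfone
Product: 18 β-hydroxy sulfone, C3 carbinol with the spatial arrangement of 3R in the target (S by CIP here because of the sulfur)
Conditions: (S)-1-methyl-3,3-diphenyltetrahydro-1H,3H-pyrrolo[1,2-c][1,3,2]oxazaborole (0.2–1.0 equiv), catecholborane (2 equiv), toluene, −40 → −20 °C; MeOH
Reagents that add atoms: none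
Why: Oxazaborolidine-catalysed (CBS) reduction: the quaternary carbon C4 acts as the large group and CH2SO2Ph as the small one, so the (S)-catalyst should give the required carbinol. This is reagent control, needed because the cage is nearly mirror-symmetric around the chain; catecholborane at low temperature does not hydroborate the diene.

Step 12
Reactants: 18 β-hydroxy sulfone
Product: 19 tricyclic β-keto sulfone (C1 ketone, C2 phenylsulfonyl as epimers, C3 hydroxyl, C7 silyl dienol ether)
Conditions: LiN(iPr)2 (3.3 equiv), THF, −78 °C → rt; aq. NH4Cl
Reagents that add atoms: none
Why: Dieckmann-type intramolecular acylation: the O,C-dianion attacks the tert-butyl ester through its sulfonyl carbanion and closes the seven-membered ring at C1–C2. The two ends sit on cis-1,3 substituents of the cyclobutane and are held within reach, and deprotonation of the product drives the closure.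

Step 13
Reactants: 19 tricyclic β-keto sulfone
Product: 21 tricyclic ketol (C3 hydroxyl, C1 ketone, C7 enone restored), via desulfonylated dienol ether 20 (not isolated)
Conditions: SmI2 (2.5 equiv), THF/MeOH, −78 °C; then HF·pyridine, THF, 0 °C
Reagents that add atoms: none
Why: Reductive desulfonylation of an α-sulfonyl ketone by samarium diiodide, which does not touch the simple ketone or the β-hydroxyl, followed by fluoride cleavage of the silyl dienol ether; protonation at the terminal carbon of the diene, or acid equilibration of any exocyclic isomer, gives the conjugated enone.

Step 14
Reactants: 21 tricyclic ketol; 22 3-methylbutanal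
Product: 23 hydroxy ester (C3 3-methylbutanoate, C1 hydroxyl trans to it, C7 enone)
Conditions: 22 (6 equiv), SmI2 (0.3 equiv), THF, −10 °C
Reagents that add atoms: none
Why: Evans–Tishchenko reduction: the hemiacetal formed from the C3 hydroxyl and 22 transfers its hydride within a samarium chelate to the C1 ketone on the face of the C3 oxygen, so the new C1 hydroxyl is trans (1,3-anti) and the isovalerate ends on C3 in the same step; the C7 enone has no β-hydroxyl and is not reduced.

Step 15
Reactants: 23 hydroxy ester; 24 3-methylbut-2-enoyl chloride
Product: 25 target, (1R,2R,3R,5R,7S,8R)-2,6,6,9-tetramethyl-5-(3-methylbutanoyloxy)-11-oxotricyclo[5.4.0.0^{2,8}]undec-9-en-3-yl 3-methylbut-2-enoate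
Conditions: 24 (2 equiv), pyridine, 4-(dimethylamino)pyridine (cat.), CH2Cl2, 0 °C → rt
Reagents that add atoms: none
Why: Acylation of the remaining secondary alcohol with nucleophilic catalysis; the weak base pyridine avoids ketene formation and deconjugation of the senecioyl group and does not promote acyl migration.

## Compound list

1 | 1-methyl-3-oxocyclobutane-1-carboxylic acid | CC1(CC(=O)C1)C(=O)O | starting material
2 | tert-butyl 1-methyl-3-oxocyclobutane-1-carboxylate | CC1(CC(=O)C1)C(=O)OC(C)(C)C | intermediate
3 | (S)-2-(methoxymethyl)pyrrolidine | COC[C@@H]1CCCN1 | starting material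
4 | tert-butyl 3-[(2S)-2-(methoxymethyl)pyrrolidin-1-yl]-1-methylcyclobut-2-ene-1-carboxylate (both double-bond positions) | COC[C@@H]1CCCN1C1=CC(C)(C(=O)OC(C)(C)C)C1 | intermediate
5 | but-2-ynoic acid | CC#CC(=O)O | starting material
6 | (Z)-3-chlorobut-2-enoic acid | C/C(Cl)=C/C(=O)O | intermediate
7 | (Z)-3-chlorobut-2-enoyl chloride | C/C(Cl)=C/C(Cl)=O | intermediate
8 | bicyclic iminium chloride (C5=N+ of the annulated product with the auxiliary amine) | CC(C)(C)OC(=O)[C@@]1(C)[C@@H]2C(=O)C=C(C)[C@H]1C2=[N+]1CCC[C@H]1COC.[Cl-] | intermediate (not isolated)
9 | tert-butyl (1R,5R,6R)-4,6-dimethyl-2,7-dioxobicyclo[3.1.1]hept-3-ene-6-carboxylate (C5 and C7 ketones; ester anti, methyl syn to the enone) | CC(C)(C)OC(=O)[C@@]1(C)[C@@H]2C(=O)C=C(C)[C@H]1C2=O | intermediate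
10 | tert-butyl 6-methyl-4-methylidene-7-oxo-2-(triisopropylsilyloxy)bicyclo[3.1.1]hept-2-ene-6-carboxylate | CC(C)(C)OC(=O)[C@@]1(C)[C@@H]2C(O[Si](C(C)C)(C(C)C)C(C)C)=CC(=C)[C@H]1C2=O | intermediate
11 | methyl 2-(trimethylsilyl)acetate | COC(=O)C[Si](C)(C)C | starting material
12 | tert-butyl 7-(2-methoxy-2-oxoethylidene)-6-methyl-4-methylidene-2-(triisopropylsilyloxy)bicyclo[3.1.1]hept-2-ene-6-carboxylate (E/Z mixture at C5=C4) | CC(C)(C)OC(=O)[C@@]1(C)[C@@H]2C(O[Si](C(C)C)(C(C)C)C(C)C)=CC(=C)[C@H]1C2=CC(=O)OC | intermediate
13 | tert-butyl 7-(2-methoxy-2-oxoethyl)-6-methyl-4-methylidene-2-(triisopropylsilyloxy)bicyclo[3.1.1]hept-2-ene-6-carboxylate (side chain on C5 cis to the tert-butyl ester) | CC(C)(C)OC(=O)[C@@]1(C)[C@@H]2C(O[Si](C(C)C)(C(C)C)C(C)C)=CC(=C)[C@H]1[C@@H]2CC(=O)OC | intermediate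
14 | monomethyl ester, the 7-(1-methoxy-1-oxopropan-2-yl) analogue of 13 (C4 epimers) | CC(C)(C)OC(=O)[C@@]1(C)[C@@H]2C(O[Si](C(C)C)(C(C)C)C(C)C)=CC(=C)[C@H]1[C@@H]2C(C)C(=O)OC | intermediate (not isolated)
15 | gem-dimethyl ester, the 7-(1-methoxy-2-methyl-1-oxopropan-2-yl) analogue of 13 | CC(C)(C)OC(=O)[C@@]1(C)[C@@H]2C(O[Si](C(C)C)(C(C)C)C(C)C)=CC(=C)[C@H]1[C@@H]2C(C)(C)C(=O)OC | intermediate
16 | methyl phenyl sulfone | CS(=O)(=O)c1ccccc1 | starting material
17 | β-keto sulfone, the 7-[2-methyl-3-oxo-4-(phenylsulfonyl)butan-2-yl] analogue of 13 | CC(C)(C)OC(=O)[C@@]1(C)[C@@H]2C(O[Si](C(C)C)(C(C)C)C(C)C)=CC(=C)[C@H]1[C@@H]2C(C)(C)C(=O)CS(=O)(=O)c1ccccc1 | intermediate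
18 | β-hydroxy sulfone, the 7-[(3S)-3-hydroxy-2-methyl-4-(phenylsulfonyl)butan-2-yl] analogue of 13 | CC(C)(C)OC(=O)[C@@]1(C)[C@@H]2C(O[Si](C(C)C)(C(C)C)C(C)C)=CC(=C)[C@H]1[C@@H]2C(C)(C)[C@H](O)CS(=O)(=O)c1ccccc1 | intermediate
19 | tricyclic β-keto sulfone (C1 ketone, C2 phenylsulfonyl epimers, C3 hydroxyl, C7 triisopropylsilyl dienol ether with C9 methylidene) | O=C1C(S(=O)(=O)c4ccccc4)[C@@H](O)C(C)(C)[C@@H]2[C@H]3C(O[Si](C(C)C)(C(C)C)C(C)C)=CC(=C)[C@@H]2[C@]31C | intermediate
20 | desulfonylated tricyclic ketol silyl dienol ether | O=C1C[C@@H](O)C(C)(C)[C@@H]2[C@H]3C(O[Si](C(C)C)(C(C)C)C(C)C)=CC(=C)[C@@H]2[C@]31C | intermediate (not isolated)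
21 | tricyclic ketol (C3 hydroxyl, C1 ketone, C7 enone, 4,4,9,11-tetramethyl) | O=C1C[C@@H](O)C(C)(C)[C@@H]2[C@H]3C(=O)C=C(C)[C@@H]2[C@]31C | intermediate
22 | 3-methylbutanal | CC(C)CC=O | starting material
23 | hydroxy ester (C1 hydroxyl, C3 3-methylbutanoate, C7 enone) | O[C@@H]1C[C@@H](OC(=O)CC(C)C)C(C)(C)[C@@H]2[C@H]3C(=O)C=C(C)[C@@H]2[C@]31C | intermediate
24 | 3-methylbut-2-enoyl chloride | CC(C)=CC(Cl)=O | starting material
25 | CNP0335239.1, (1R,2R,3R,5R,7S,8R)-2,6,6,9-tetramethyl-5-(3-methylbutanoyloxy)-11-oxotricyclo[5.4.0.0^{2,8}]undec-9-en-3-yl 3-methylbut-2-enoate | CC(C)=CC(=O)O[C@@H]1C[C@@H](OC(=O)CC(C)C)C(C)(C)[C@@H]2[C@H]3C(=O)C=C(C)[C@@H]2[C@]31C | target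

## Step count and least certain steps

Total: 15 steps. Longest linear sequence: 13 steps (1, 2, 5–15); steps 3 and 4 form a two-step side branch.

**Step 5 (key step).** Three things can go wrong.
- The second ring closure may lose to intermolecular acylation or oligomerisation, because the bridged transition state on a four-membered ring is strained.
- The C5–C6 bond may be cleaved during hydrolysis of 8, or on any contact of 9 with nucleophiles, because retro-Claisen opening releases the strain of the cyclobutanone.
- The face selection (methyl against tert-butyl ester) and the choice between the two α-carbons may be modest, and the sense of the latter rests on a rotamer model.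

Fallback with known reactions: the two bonds are made in separate flasks. Enamine F9, made as in step 2 from ketone 2 and 2-(methoxymethyl)pyrrolidine of the handedness that gives the drawn product, is C-acylated with 7 at −78 °C (enamine acylation) and hydrolysed at pH 5 to tert-butyl 2-[(2Z)-3-chlorobut-2-enoyl]-1-methyl-3-oxocyclobutane-1-carboxylate F1, an enolised β-diketone in which the auxiliary's choice of α-carbon is stored at the quaternary centre. Treatment of F1 with 2.2 equiv of LiN(SiMe3)2 gives the β-diketone dianion, whose α′-carbon (C10) displaces chloride at C9 by intramolecular addition–elimination. This returns to 9.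

**Step 7.** Addition of the enolate to the C5 ketone may be slow or reversible, because that carbon is flanked by two bridgeheads and shielded on one face by the ester and on the other by the bridge. The fallback changes the olefination mechanism and brings one methyl group with it. Ketone 10 is treated with lithium prop-1-yn-1-olate (from ethyl 2,2-dibromopropanoate and tert-butyllithium); the β-lactone enolate opens to 2-alkylidenepropanoic acid F2, which Me3SiCHN2 converts to its methyl ester F3. Copper hydride reduction of F3 as in step 8 gives 14, and a single methylation as in step 9 returns to 15.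

**Step 8.** Hydride may be delivered to the face of the tert-butyl ester, because both faces of C5 are hindered and the preference for the bridge side rests on analogy. This would put C4 on the wrong side, where it cannot reach C1. The fallback replaces substrate control by ligand control and recycles the wrong epimer. The C5 epimer F4 is selenenylated (LiN(iPr)2, PhSeBr) to α-phenylselanyl ester F5, and oxidation with H2O2 and syn-elimination regenerate 12. The E and Z isomers of 12 are then separated and each is reduced with the enantiomer of a chiral bisphosphine–copper hydride catalyst that is matched to the bridge face (enantioselective 1,4-reduction of β,β-disubstituted enoates). This returns to 13.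

**Step 12.** The carbanion may fail to acylate the hindered tert-butyl ester, or the C3 alkoxide may compete (lactonisation, or reversal of the sulfone–carbonyl addition), because the leaving group is poor and a free alkoxide is present. The fallback changes the electrophile and protects the carbinol. Hydroxy sulfone 18 is treated with Et3SiOTf and 2,6-lutidine, which silylates C3–OH and cleaves the tert-butyl ester; aqueous work-up gives acid F6. 1,1′-Carbonyldiimidazole gives acyl imidazolide F7, and LiN(SiMe3)2 closes the ring to the C3 triethylsilyl ether of the cyclic keto sulfone, F8. SmI2 and then HF·pyridine (which removes both silyl groups) return to 21.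

## Further compounds

F1 | step 5 | tert-butyl 2-[(2Z)-3-chlorobut-2-enoyl]-1-methyl-3-oxocyclobutane-1-carboxylate (enolised; acyl-bearing carbon not defined) | CC(C)(C)OC(=O)[C@@]1(C)C(C(=O)/C=C(/C)Cl)C(=O)C1
F2 | step 7 | 2-alkylidenepropanoic acid from 10 (C5=C4(CH3)–CO2H, E/Z mixture) | CC(C)(C)OC(=O)[C@@]1(C)[C@@H]2C(O[Si](C(C)C)(C(C)C)C(C)C)=CC(=C)[C@H]1C2=C(C)C(=O)O
F3 | step 7 | methyl ester of F2 | CC(C)(C)OC(=O)[C@@]1(C)[C@@H]2C(O[Si](C(C)C)(C(C)C)C(C)C)=CC(=C)[C@H]1C2=C(C)C(=O)OC
F4 | step 8 | C5 epimer of 13 (side chain on the bridge side) | CC(C)(C)OC(=O)[C@@]1(C)[C@@H]2C(O[Si](C(C)C)(C(C)C)C(C)C)=CC(=C)[C@H]1[C@H]2CC(=O)OC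
F5 | step 8 | α-phenylselanyl ester of F4 (C4 epimers) | CC(C)(C)OC(=O)[C@@]1(C)[C@@H]2C(O[Si](C(C)C)(C(C)C)C(C)C)=CC(=C)[C@H]1[C@H]2C([Se]c1ccccc1)C(=O)OC
F6 | step 12 | carboxylic acid from 18 with C3 triethylsilyl ether | OC(=O)[C@@]1(C)[C@@H]2C(O[Si](C(C)C)(C(C)C)C(C)C)=CC(=C)[C@H]1[C@@H]2C(C)(C)[C@H](O[Si](CC)(CC)CC)CS(=O)(=O)c1ccccc1
F7 | step 12 | acyl imidazolide of F6 | O=C(n1ccnc1)[C@@]1(C)[C@@H]2C(O[Si](C(C)C)(C(C)C)C(C)C)=CC(=C)[C@H]1[C@@H]2C(C)(C)[C@H](O[Si](CC)(CC)CC)CS(=O)(=O)c1ccccc1
F8 | step 12 | tricyclic β-keto sulfone with C3 triethylsilyl ether | O=C1C(S(=O)(=O)c4ccccc4)[C@@H](O[Si](CC)(CC)CC)C(C)(C)[C@@H]2[C@H]3C(O[Si](C(C)C)(C(C)C)C(C)C)=CC(=C)[C@@H]2[C@]31C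
F9 | step 5 | tert-butyl 3-[2-(methoxymethyl)pyrrolidin-1-yl]-1-methylcyclobut-2-ene-1-carboxylate (both double-bond positions; one enantiomer of the auxiliary, its stereocentre left unspecified in the SMILES) | COCC1CCCN1C1=CC(C)(C(=O)OC(C)(C)C)C1
A1 | alternative 1 | tricyclic homoallylic alcohol (C7 hydroxyl, C9 exocyclic methylene, C1 silyl ether, C3 isovalerate) | CC(C)(C)[Si](C)(C)O[C@@H]1C[C@@H](OC(=O)CC(C)C)C(C)(C)[C@@H]2[C@H]3[C@H](O)CC(=C)[C@@H]2[C@]31C
A2 | alternative 2 | tricyclic 1,3-diketone (C1 and C3 ketones, C7 methylene) | O=C1CC(=O)C(C)(C)[C@@H]2[C@H]3CC=C(C)[C@@H]2[C@]31C
A3 | alternative 3 | bicyclo[4.1.1]octan-8-one with C10 ethyl ester, C11 methyl, C1 hydroxyl and C3 dioxolane | CCOC(=O)[C@H]1[C@H]2C(=O)[C@]1(C)[C@H](O)CC3(OCCO3)C2(C)C
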